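A direct plan would buy rings A and C and the C5 stereocentre in (+)-carnosic acid A1, convert ring C into its 11,12,14-trimethyl ether and reduce the C20 acid to the neopentyl alcohol A2.
Solvolysis of the C20 mesylate of A2 would move the arene from C10 to C20 and let water add to C10 (icetexanol A3). Benzylic oxidation at C7 (hydroxy ketone A4) and oxidative demethylation would finish, with the 10-OH closing the hemiketal last.
Weakest step, the cationic aryl shift with water capture: it would have to make ring B and set C10 in one event. A tertiary C10 cation flanked by C1-H2 and C5-H should lose a proton as readily as it takes up water, and only an assumed tight phenonium ion would fix the face of attack.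
Second, the benzylic oxidation of A3: C7-H2, C20-H2 and the isopropyl methine are all benzylic on a very electron-rich arene. Site selectivity and survival of the ring under Cr(VI)/peroxide would be doubtful, and this comes late.
Third, the ring C detour: catechol to quinone to trimethyl ether and back to quinone costs four operations that build no skeletal bond. It also starts with a selective mono-O-methylation of an air-sensitive catechol.

**Retrosynthetic overview**
1. Feature used: the five-membered ring O–C7–C6–C5–C10 inside the oxa-bridge is a γ-lactone at the oxidation level of C7. It is made first, as a γ,γ-disubstituted butenolide, and rings A and B are then attached to it.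
2. Komaroviquinone ⇐ C7–C8 (ring B, bridge, C7): the C8 carbanion of a masked quinone (bisketal from anodic oxidation) attacks the lactone carbonyl C7 across the ring oxygen, and hydrolysis follows.
3. cis-Lactone ⇐ C4–C5 (ring A, C5): HAT-initiated 6-exo radical cyclisation of the C3=C4 prenyl terminus onto C5 of the butenolide (key step).
4. Butenolide ⇐ C5=C6 and O–C7 from Ph3P=C=C=O ⇐ C9–C20 by aryl–copper opening of a Sharpless epoxide, which sets C10 by reagent control.
5. Ring order: C (arene) → lactone ring of the bridge → A → B. C10 is never a cation, C7 needs no C–H oxidation, ring C is oxidised once, and the 6-7-6 core first appears in the last step.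

Key step: step 8

Assumptions: the icetexane numbering of the target (ring A = C1–C5, C10; ring B = C5–C10, C20; ring C = C8, C9, C11–C14) is used for all intermediates. Only reagents whose carbon atoms enter the skeleton are numbered (2, 15). D-(−)-tartrate is taken to give the (R)-epoxide, as it does with other 2-alkylallyl alcohols.

Step 1
Reactants: 1 1,2,4-trimethoxybenzene; 2 acetone
Product: 4 2-(2,3,6-trimethoxyphenyl)propan-2-ol, via (2,3,6-trimethoxyphenyl)lithium 3 (not isolated)
Conditions: n-BuLi, THF, 0 °C to rt; acetone, −78 °C to rt; H2O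
Reagents that add atoms: acetone, CC(C)=O
Why: Directed ortho-metalation should occur at C3, the position flanked by two methoxy groups, and the aryllithium adds 1,2 to acetone; no stereocentre is formed.

Step 2
Reactants: 4 2-(2,3,6-trimethoxyphenyl)propan-2-ol
Product: 5 2-isopropyl-1,3,4-trimethoxybenzene
Conditions: Et3SiH, CF3CO2H, CH2Cl2, 0 °C to rt
Reagents that add atoms: none
Why: Ionic hydrogenation: the tertiary benzylic cation, stabilised by two ortho methoxy groups, is trapped by silane hydride, and the aryl ethers are inert.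

Step 3
Reactants: 6 5-bromo-2-methylpent-2-ene; 7 prop-2-yn-1-ol
Product: 9 6-methyl-2-methylidenehept-5-en-1-ol, via (4-methylpent-3-en-1-yl)magnesium bromide 8 (not isolated)
Conditions: Mg, THF, rt; 7 (0.45 equiv), CuI (10 mol %), THF/Et2O, −10 °C to rt; H2O
Reagents that add atoms: none
Why: Copper-catalysed carbomagnesiation of the propargylic magnesium alkoxide places the alkyl group on the internal alkyne carbon through a chelated vinylmagnesium species, and hydrolysis gives the 2-substituted allylic alcohol.

Step 4
Reactants: 9 6-methyl-2-methylidenehept-5-en-1-ol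
Product: 10 [(2R)-2-(4-methylpent-3-en-1-yl)oxiran-2-yl]methanol
Conditions: Ti(OiPr)4 (10 mol %), D-(−)-DIPT (12 mol %), t-BuOOH, 4 Å MS, CH2Cl2, −20 °C
Reagents that add atoms: tert-butyl hydroperoxide, CC(C)(C)OO
Why: Sharpless asymmetric epoxidation touches only the alkene that carries the allylic OH, not the remote trisubstituted alkene, and the tartrate ligand sets C10 by reagent control.

Step 5
Reactants: 5 2-isopropyl-1,3,4-trimethoxybenzene; 10 [(2R)-2-(4-methylpent-3-en-1-yl)oxiran-2-yl]methanol
Product: 13 (2S)-2-[(4-isopropyl-2,3,5-trimethoxyphenyl)methyl]-6-methylhept-5-ene-1,2-diol, via aryllithium 11 (not isolated), via arylmagnesium bromide 12 (not isolated)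
Conditions: 5 (2.3 equiv), n-BuLi, TMEDA, THF, 0 °C to rt; MgBr2·OEt2, 0 °C; CuI (10 mol %), 10, −30 to 0 °C; H2O
Reagents that add atoms: none
Why: Directed ortho-metalation should take the more acidic C–H (ortho to the 4-OMe and meta to two further OMe groups, the future C9), and copper-catalysed SN2 opening of the epoxide at its unsubstituted CH2 forms C9–C20 while the C10–O bond, and hence the configuration, stays intact.

Step 6
Reactants: 13 (2S)-2-[(4-isopropyl-2,3,5-trimethoxyphenyl)methyl]-6-methylhept-5-ene-1,2-diol
Product: 14 (2S)-2-hydroxy-2-[(4-isopropyl-2,3,5-trimethoxyphenyl)methyl]-6-methylhept-5-enal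
Conditions: IBX, DMSO, rt
Reagents that add atoms: none
Why: IBX oxidises the primary alcohol of a 1,2-diol without glycol cleavage, the tertiary OH is inert, and C10 bears no hydrogen, so it cannot epimerise.

Step 7
Reactants: 14 (2S)-2-hydroxy-2-[(4-isopropyl-2,3,5-trimethoxyphenyl)methyl]-6-methylhept-5-enal; 15 (triphenylphosphoranylidene)ketene
Product: 17 (5S)-5-[(4-isopropyl-2,3,5-trimethoxyphenyl)methyl]-5-(4-methylpent-3-en-1-yl)furan-2(5H)-one, via acyl ylide ester 16 (not isolated)
Conditions: Ph3P=C=C=O, toluene, 90 °C
Reagents that add atoms: (triphenylphosphoranylidene)ketene, O=C=C=P(c1ccccc1)(c1ccccc1)c1ccccc1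
Why: The tertiary OH adds to the cumulated ylide (Bestmann ylide) and the resulting ester ylide undergoes an intramolecular Wittig reaction with the aldehyde, which closes the butenolide (O–C7 and C5=C6) without touching C10.

Step 8
Reactants: 17 (5S)-5-[(4-isopropyl-2,3,5-trimethoxyphenyl)methyl]-5-(4-methylpent-3-en-1-yl)furan-2(5H)-one
Product: 18 (3aS,7aS)-7a-[(4-isopropyl-2,3,5-trimethoxyphenyl)methyl]-4,4-dimethylhexahydro-1-benzofuran-2(3H)-one
Conditions: Fe(acac)3 (30 mol %), PhSiH3, EtOH, 60 °C, 0.02 M
Reagents that add atoms: none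
Why: An iron hydride formed from Fe(acac)3 and PhSiH3 transfers a hydrogen atom to C3 of the trisubstituted alkene, the nucleophilic tertiary C4 radical adds to the electrophilic β-carbon C5 of the butenolide, and the C6 α-acyl radical is reduced and protonated by ethanol. The closest known reaction type is the HAT-initiated reductive olefin coupling (Giese-type radical conjugate addition) in its intramolecular form. Ring A closes 6-exo-trig through a chair-like transition state, forming the most congested bond of the target, between quaternary C4 and C5 next to fully substituted C10. C5 is controlled by C10: the four-atom tether is anchored on C10 beside the planar lactone, so C4 can reach C5 only from the face that carries C1, which enforces the cis-fused lactone with H-5 syn to C20 (5S from 10S). The step needs hydrogen-atom transfer to the electron-rich alkene rather than to the electron-poor butenolide, which is the normal polarity preference of iron hydrides, and it needs cyclisation to beat a second hydrogen transfer, which dilution and the matched nucleophilic-radical/acceptor pair favour. The precursor has one stereocentre and one non-aromatic ring, and the product holds ring A, the lactone ring of the bridge and both carbon stereocentres C5 and C10.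

Step 9
Reactants: 18 (3aS,7aS)-7a-[(4-isopropyl-2,3,5-trimethoxyphenyl)methyl]-4,4-dimethylhexahydro-1-benzofuran-2(3H)-one
Product: 19 (3aS,7aS)-7a-[(2-bromo-4-isopropyl-3,5,6-trimethoxyphenyl)methyl]-4,4-dimethylhexahydro-1-benzofuran-2(3H)-one
Conditions: NBS, MeCN, 0 °C
Reagents that add atoms: N-bromosuccinimide, O=C1CCC(=O)N1Br
Why: Electrophilic aromatic bromination can only occur at C8, the single free position of the activated ring, and no alkene is left to compete.

Step 10
Reactants: 19 (3aS,7aS)-7a-[(2-bromo-4-isopropyl-3,5,6-trimethoxyphenyl)methyl]-4,4-dimethylhexahydro-1-benzofuran-2(3H)-one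
Product: 20 (3aS,7aS)-7a-[(2-bromo-4-isopropyl-3,3,5,6,6-pentamethoxycyclohexa-1,4-dien-1-yl)methyl]-4,4-dimethylhexahydro-1-benzofuran-2(3H)-one
Conditions: Pt anode, Pt cathode, undivided cell, constant current, MeOH, Et4NOTs, 2,6-lutidine, 0 °C
Reagents that add atoms: methanol, CO
Why: Anodic two-electron oxidation of a 1,4-dimethoxyarene with methanol capture at the ipso carbons C11 and C14 gives the quinone bisketal, while the C–Br bond and the stereocentres are untouched and the lutidine buffer should keep the lactone from methanolysis.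

Step 11
Reactants: 20 (3aS,7aS)-7a-[(2-bromo-4-isopropyl-3,3,5,6,6-pentamethoxycyclohexa-1,4-dien-1-yl)methyl]-4,4-dimethylhexahydro-1-benzofuran-2(3H)-one
Product: 23 komaroviquinone (5S,7S,10S), via C8-lithio bisketal 21 (not isolated), via bridged bisketal hemiketal 22 (not isolated)
Conditions: n-BuLi (1.05 equiv), THF/Et2O, −100 to −40 °C; then 1 M HCl, THF, 0 °C to rt
Reagents that add atoms: water, O
Why: Parham-type cyclisation: at −100 °C bromine–lithium exchange on the vinyl bromide should outrun butyl addition to the lactone, the C8 carbanion held over the lactone by the C20 methylene adds to C7 (a six-membered closure counted through the ring oxygen, which also closes the seven-membered ring B), the bridge permits only the 7S hemiketal, and dilute acid then hydrolyses both ketals to the quinone without opening the bridgehead hemiketal.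

**Compound list**
1 | 1,2,4-trimethoxybenzene | COc1ccc(OC)c(OC)c1 | starting material
2 | acetone | CC(C)=O | starting material
3 | (2,3,6-trimethoxyphenyl)lithium | [Li]c1c(OC)ccc(OC)c1OC | intermediate
4 | 2-(2,3,6-trimethoxyphenyl)propan-2-ol | COc1ccc(OC)c(OC)c1C(C)(C)O | intermediate
5 | 2-isopropyl-1,3,4-trimethoxybenzene | COc1ccc(OC)c(OC)c1C(C)C | intermediate
6 | 5-bromo-2-methylpent-2-ene | CC(C)=CCCBr | starting material
7 | prop-2-yn-1-ol | C#CCO | starting material
8 | (4-methylpent-3-en-1-yl)magnesium bromide | CC(C)=CCC[Mg]Br | intermediate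
9 | 6-methyl-2-methylidenehept-5-en-1-ol | C=C(CO)CCC=C(C)C | intermediate
10 | [(2R)-2-(4-methylpent-3-en-1-yl)oxiran-2-yl]methanol | OC[C@]1(CCC=C(C)C)CO1 | intermediate
11 | (4-isopropyl-2,3,5-trimethoxyphenyl)lithium | [Li]c1cc(OC)c(C(C)C)c(OC)c1OC | intermediate
12 | (4-isopropyl-2,3,5-trimethoxyphenyl)magnesium bromide | Br[Mg]c1cc(OC)c(C(C)C)c(OC)c1OC | intermediate
13 | (2S)-2-[(4-isopropyl-2,3,5-trimethoxyphenyl)methyl]-6-methylhept-5-ene-1,2-diol | COc1cc(C[C@@](CO)(O)CCC=C(C)C)c(OC)c(OC)c1C(C)C | intermediate
14 | (2S)-2-hydroxy-2-[(4-isopropyl-2,3,5-trimethoxyphenyl)methyl]-6-methylhept-5-enal | COc1cc(C[C@@](C=O)(O)CCC=C(C)C)c(OC)c(OC)c1C(C)C | intermediate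
15 | (triphenylphosphoranylidene)ketene | O=C=C=P(c1ccccc1)(c1ccccc1)c1ccccc1 | starting material
16 | (triphenylphosphoranylidene)acetate ester of 14 (acyl ylide) | COc1cc(C[C@@](C=O)(OC(=O)C=P(c2ccccc2)(c2ccccc2)c2ccccc2)CCC=C(C)C)c(OC)c(OC)c1C(C)C | intermediate
17 | (5S)-5-[(4-isopropyl-2,3,5-trimethoxyphenyl)methyl]-5-(4-methylpent-3-en-1-yl)furan-2(5H)-one | COc1cc(C[C@@]2(CCC=C(C)C)C=CC(=O)O2)c(OC)c(OC)c1C(C)C | intermediate
18 | (3aS,7aS)-7a-[(4-isopropyl-2,3,5-trimethoxyphenyl)methyl]-4,4-dimethylhexahydro-1-benzofuran-2(3H)-one | COc1cc(C[C@@]23CCCC(C)(C)[C@@H]2CC(=O)O3)c(OC)c(OC)c1C(C)C | intermediate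
19 | (3aS,7aS)-7a-[(2-bromo-4-isopropyl-3,5,6-trimethoxyphenyl)methyl]-4,4-dimethylhexahydro-1-benzofuran-2(3H)-one | COc1c(Br)c(C[C@@]23CCCC(C)(C)[C@@H]2CC(=O)O3)c(OC)c(OC)c1C(C)C | intermediate
20 | (3aS,7aS)-7a-[(2-bromo-4-isopropyl-3,3,5,6,6-pentamethoxycyclohexa-1,4-dien-1-yl)methyl]-4,4-dimethylhexahydro-1-benzofuran-2(3H)-one | COC1=C(C(C)C)C(OC)(OC)C(Br)=C(C[C@@]23CCCC(C)(C)[C@@H]2CC(=O)O3)C1(OC)OC | intermediate
21 | C8-lithio quinone bisketal lactone | COC1=C(C(C)C)C(OC)(OC)C([Li])=C(C[C@@]23CCCC(C)(C)[C@@H]2CC(=O)O3)C1(OC)OC | intermediate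
22 | komaroviquinone 11,14-bis(dimethyl ketal) (bridged hemiketal) | COC1=C(C(C)C)C(OC)(OC)C2=C(C[C@@]34CCCC(C)(C)[C@@H]3C[C@]2(O)O4)C1(OC)OC | intermediate
23 | komaroviquinone | COC1=C(C(C)C)C(=O)C2=C(C[C@@]34CCCC(C)(C)[C@@H]3C[C@]2(O)O4)C1=O | target

Total step count: 11. Longest linear sequence: 9 (steps 1, 2, 5–11, or equally steps 3–11).

**Steps most likely to fail**

Step 8 (radical cyclisation). The tertiary C4 radical may be quenched by a second hydrogen-atom transfer before it reaches the hindered C5, or the iron hydride may reduce the butenolide. The fallback separates radical generation from the hydride source. From 17, Markovnikov addition of HBr (HBr/AcOH, 0 °C) would give the tertiary bromide (5S)-5-(4-bromo-4-methylpentyl)-5-[(4-isopropyl-2,3,5-trimethoxyphenyl)methyl]furan-2(5H)-one F1. A tin hydride chain cyclisation with the hydrogen donor kept scarce (Bu3SnH by syringe pump, AIBN, benzene, 80 °C) would then lead back to 18, with the same tether control of C5.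

Step 11 (carbanion closure). Butyl addition to the lactone may compete with the exchange, or the vinyllithium may be lost by proton transfer from C6-H2. The fallback closes the ring at the aldehyde oxidation level. From 20, DIBAL-H (CH2Cl2, −78 °C) would give the lactol F5. n-BuLi (2.1 equiv, the first for the OH) would trigger exchange and addition to the far more electrophilic ring-opened aldehyde, giving the 7,10-diol F6. Oxidation of its secondary allylic alcohol (MnO2 or Dess–Martin periodinane) would return to 22, which is hydrolysed as in step 11.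

Step 10 (anodic bisketalisation). Side-chain oxidation at C20 or at the isopropyl methine may compete with ipso methoxylation of the crowded ring, or the lactone may suffer methanolysis. The fallback avoids the electrolysis and the ketals. From 19, CAN (MeCN/H2O, 0 °C) would give the bromoquinone lactone F2, and Na2S2O4 would reduce it to the bromohydroquinone F3. Excess n-BuLi (3.2 equiv, THF, −78 °C; two equivalents for the phenols) would effect exchange and closure to the hydroquinone hemiketal F4. Oxidation by air or Ag2O on work-up would then give 23.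

**Further compounds**
F1 | step 8 | (5S)-5-(4-bromo-4-methylpentyl)-5-[(4-isopropyl-2,3,5-trimethoxyphenyl)methyl]furan-2(5H)-one | COc1cc(C[C@@]2(CCCC(C)(C)Br)C=CC(=O)O2)c(OC)c(OC)c1C(C)C
F2 | step 10 | 2-bromo-3-{[(3aS,7aS)-4,4-dimethyl-2-oxohexahydro-1-benzofuran-7a(2H)-yl]methyl}-6-isopropyl-5-methoxy-1,4-benzoquinone | COC1=C(C(C)C)C(=O)C(Br)=C(C[C@@]23CCCC(C)(C)[C@@H]2CC(=O)O3)C1=O
F3 | step 10 | (3aS,7aS)-7a-[(2-bromo-3,6-dihydroxy-4-isopropyl-5-methoxyphenyl)methyl]-4,4-dimethylhexahydro-1-benzofuran-2(3H)-one | COc1c(O)c(C[C@@]23CCCC(C)(C)[C@@H]2CC(=O)O3)c(Br)c(O)c1C(C)C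
F4 | step 10 | komaroviquinone hydroquinone (11,14-dihydroxy bridged hemiketal) | COc1c(O)c2C[C@@]34CCCC(C)(C)[C@@H]3C[C@](O)(O4)c2c(O)c1C(C)C
F5 | step 11 | lactol of 20 (2-hydroxy-octahydrobenzofuran, C7 epimers) | COC1=C(C(C)C)C(OC)(OC)C(Br)=C(C[C@@]23CCCC(C)(C)[C@@H]2CC(O)O3)C1(OC)OC
F6 | step 11 | (5S,10S)-7,10-dihydroxy-icetexane quinone bisketal (C7 epimers) | COC1=C(C(C)C)C(OC)(OC)C2=C(C[C@@]3(O)CCCC(C)(C)[C@@H]3CC2O)C1(OC)OC
A1 | direct plan | (+)-carnosic acid | CC(C)c1cc2CC[C@H]3C(C)(C)CCC[C@]3(C(=O)O)c2c(O)c1O
A2 | direct plan | (5S,10R)-11,12,14-trimethoxyabieta-8,11,13-trien-20-ol | CC(C)c1c(OC)c2CC[C@H]3C(C)(C)CCC[C@]3(CO)c2c(OC)c1OC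
A3 | direct plan | (5S,10S)-11,12,14-trimethoxyicetexa-8,11,13-trien-10-ol | CC(C)c1c(OC)c2CC[C@H]3C(C)(C)CCC[C@]3(O)Cc2c(OC)c1OC
A4 | direct plan | (5S,10S)-10-hydroxy-11,12,14-trimethoxyicetexa-8,11,13-trien-7-one | CC(C)c1c(OC)c2C(=O)C[C@H]3C(C)(C)CCC[C@]3(O)Cc2c(OC)c1OC
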